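**Retrosynthetic overview**

1. Target triacid 32 ⇐ trimethyl ester 31 ⇐ 13,17-diol 28 (reductive allylic transposition makes the 16-methylene) ⇐ tetracycle 25/26 (C11=C12 hydrogenation, C6 equilibration).
2. Structural feature used: the C/D bicyclo[3.2.1]octane is a seven-membered ring C8–C9–C11–C12–C13–C16–C15 spanned by the single carbon C14. Cutting C8–C9 and C12–C13 leaves a cyclopentadiene (C8, C15, C16, C13, C14) and a three-carbon unit C9–C11–C12 carried on C10 as an allene.
3. The tether C10–C5–C6 closes ring B (C5, C6, C8, C9, C10) in the same metal-catalysed allene–diene (4+3) cycloaddition that closes ring C.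
4. Precursor 24 ⇐ ring A allene triester 19 + cyclopentenone 20 (C6–C8 by conjugate addition–elimination, C17 by Baylis–Hillman hydroxymethylation, then silyl dienol ether).
5. 19 ⇐ C5 set by an organocatalytic malonate–enal Michael addition; ring A closed by alkylation with a three-carbon unit; C4 methylation and C10 propargyl-ester Ireland–Claisen both anti to the C5 side chain. Ring order: A, then B and C together on the five-membered ring that becomes D.

Key step: step 15

Remark: gibberellane numbering (C1–C20) is used for the atoms of all intermediates; C17 is the future exocyclic methylene carbon.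
Assumption: the two C6 epimers formed in step 12 are not separated; compounds 21–25 are carried as the epimer pair (C6 left open in their SMILES) and converge in step 16.
Remark: C17 is carried as a silyloxymethyl group, not a silylmethyl group, because putting a silylmethyl group on C16 after the allene is in place would need electrophilic iodine and palladium, which a β-allenic ester does not survive.

**Route**

Step 1
Reactants: 1 3-[(tert-butyldimethylsilyl)oxy]propanal; 2 (triphenylphosphoranylidene)acetaldehyde
Product: 3 (E)-5-[(tert-butyldimethylsilyl)oxy]pent-2-enal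
Conditions: toluene, 80 °C
Reagents that add atoms: none
Why: Wittig olefination with a stabilised formyl ylide, which gives the (E)-enal and supplies C4 and C19 next to the future C5.

Step 2
Reactants: 3 (E)-5-[(tert-butyldimethylsilyl)oxy]pent-2-enal; 4 dibenzyl malonate
Product: 5 dibenzyl 2-[(3R)-1-[(tert-butyldimethylsilyl)oxy]-5-oxopentan-3-yl]malonate
Conditions: (S)-2-[bis(3,5-bis(trifluoromethyl)phenyl)(trimethylsilyloxy)methyl]pyrrolidine (10 mol %), EtOH, 0 °C
Reagents that add atoms: none
Why: iminium-catalysed Michael addition of a malonate to an (E)-enal, in which the aryl(silyloxy)methyl group of the (S)-catalyst shields one face of the iminium ion so that the malonate carbon (future C10) should add to the other face of C5 and set the (R) centre that becomes the 5β-hydrogen centre of the target.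

Step 3
Reactants: 5 dibenzyl 2-[(3R)-1-[(tert-butyldimethylsilyl)oxy]-5-oxopentan-3-yl]malonate
Product: 6 dibenzyl 2-[(3R)-1-[(tert-butyldimethylsilyl)oxy]-5-methoxy-5-oxopentan-3-yl]malonate
Conditions: PDC ((C5H5NH)2Cr2O7), MeOH, DMF, 25 °C
Reagents that add atoms: methanol (CO)
Why: oxidative esterification of the aldehyde through its methyl hemiacetal by hexavalent chromium, which turns C19 into the methyl ester and leaves the silyl ether, the benzyl esters and the non-enolisable C5 centre alone.

Step 4
Reactants: 6 dibenzyl 2-[(3R)-1-[(tert-butyldimethylsilyl)oxy]-5-methoxy-5-oxopentan-3-yl]malonate; 7 1,3-dibromopropane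
Product: 8 dibenzyl 2-(3-bromopropyl)-2-[(3R)-1-[(tert-butyldimethylsilyl)oxy]-5-methoxy-5-oxopentan-3-yl]malonate
Conditions: NaH, DMF, 0 °C; 7 (5 equiv), 25 → 50 °C
Reagents that add atoms: none
Why: malonate alkylation (SN2), in which only the malonate C–H is acidic enough for NaH and the excess dibromide suppresses double alkylation, so that C10 receives the chain C1–C3.

Step 5
Reactants: 8 dibenzyl 2-(3-bromopropyl)-2-[(3R)-1-[(tert-butyldimethylsilyl)oxy]-5-methoxy-5-oxopentan-3-yl]malonate
Product: 9 1,1-dibenzyl 3-methyl (2R)-2-[2-[(tert-butyldimethylsilyl)oxy]ethyl]cyclohexane-1,1,3-tricarboxylate (ring A; both C4 epimers)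
Conditions: LiN(SiMe3)2, THF–DMPU, −78 → 0 °C
Reagents that add atoms: none
Why: 6-exo-tet intramolecular alkylation of the only possible ester enolate (C4) on the primary bromide closes ring A, and the C4 configuration does not matter because C4 is enolised again in step 6.

Step 6
Reactants: 9 1,1-dibenzyl 3-methyl (2R)-2-[2-[(tert-butyldimethylsilyl)oxy]ethyl]cyclohexane-1,1,3-tricarboxylate
Product: 10 1,1-dibenzyl 3-methyl (2R,3R)-2-[2-[(tert-butyldimethylsilyl)oxy]ethyl]-3-methylcyclohexane-1,1,3-tricarboxylate (C18 methyl trans to the C5 side chain)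
Conditions: LiN(iPr)2, THF, −78 °C; MeI, DMPU, −78 → −20 °C
Reagents that add atoms: iodomethane (CI)
Why: enolate alkylation of a 2-substituted cyclohexanecarboxylate, in which allylic 1,3-strain turns the C5 side chain axial and the electrophile enters the exocyclic enolate anti to it, so the methyl group should end trans to C6 and the C19 ester cis, as in the target.

Step 7
Reactants: 10 1,1-dibenzyl 3-methyl (2R,3R)-2-[2-[(tert-butyldimethylsilyl)oxy]ethyl]-3-methylcyclohexane-1,1,3-tricarboxylate
Product: 12 2-[2-[(tert-butyldimethylsilyl)oxy]ethyl]-3-(methoxycarbonyl)-3-methylcyclohexane-1-carboxylic acid (both C10 epimers), via geminal diacid 11 (not isolated)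
Conditions: H2 (1 atm), Pd/C, EtOAc, 25 °C; then pyridine, 100 °C
Reagents that add atoms: none
Why: hydrogenolysis of both benzyl esters followed by malonic acid decarboxylation leaves one carboxyl (C20) on C10, whose configuration is set later in step 9.

Step 8
Reactants: 12 2-[2-[(tert-butyldimethylsilyl)oxy]ethyl]-3-(methoxycarbonyl)-3-methylcyclohexane-1-carboxylic acid; 13 propargyl bromide
Product: 14 1-methyl 3-(prop-2-yn-1-yl) 2-[2-[(tert-butyldimethylsilyl)oxy]ethyl]-1-methylcyclohexane-1,3-dicarboxylate
Conditions: K2CO3, DMF, 25 °C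
Reagents that add atoms: none
Why: carboxylate O-alkylation (SN2 esterification) gives the propargyl ester that carries the future C9, C11 and C12.

Step 9
Reactants: 14 1-methyl 3-(prop-2-yn-1-yl) 2-[2-[(tert-butyldimethylsilyl)oxy]ethyl]-1-methylcyclohexane-1,3-dicarboxylate
Product: 17 2-[2-[(tert-butyldimethylsilyl)oxy]ethyl]-3-(methoxycarbonyl)-3-methyl-1-(propa-1,2-dien-1-yl)cyclohexane-1-carboxylic acid (allene trans to the C5 side chain), via silyl ketene acetal 15 (not isolated), via trimethylsilyl ester 16 (not isolated)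
Conditions: Me3SiOTf, Et3N, toluene, 0 → 70 °C; then aqueous pH 5 buffer
Reagents that add atoms: none
Why: Ireland–Claisen rearrangement of a propargyl ester to an α-allenyl acid, in which soft enolisation (silyl triflate and tertiary amine) makes the ketene acetal at the only enolisable carbon (C10) without deprotonating the acetylenic C–H, and the [3,3] shift delivers C9 to the face anti to the C5 side chain and the C19 ester, so the quaternary C10 should carry the allene cis to H5.

Step 10
Reactants: 17 2-[2-[(tert-butyldimethylsilyl)oxy]ethyl]-3-(methoxycarbonyl)-3-methyl-1-(propa-1,2-dien-1-yl)cyclohexane-1-carboxylic acid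
Product: 18 2-(carboxymethyl)-3-(methoxycarbonyl)-3-methyl-1-(propa-1,2-dien-1-yl)cyclohexane-1-carboxylic acid
Conditions: CrO3, H2SO4, H2O, acetone, 0 °C
Reagents that add atoms: water (O)
Why: Jones oxidation, in which the acidic medium cleaves the primary silyl ether and chromic acid takes the freed alcohol through the aldehyde hydrate to the C7 acid while the allene and the quaternary centres are inert at 0 °C.

Step 11
Reactants: 18 2-(carboxymethyl)-3-(methoxycarbonyl)-3-methyl-1-(propa-1,2-dien-1-yl)cyclohexane-1-carboxylic acid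
Product: 19 dimethyl 2-(2-methoxy-2-oxoethyl)-1-methyl-3-(propa-1,2-dien-1-yl)cyclohexane-1,3-dicarboxylate (ring A allene triester; C19 and C20 esters cis to the C6 side chain)
Conditions: Me3SiCHN2, MeOH–toluene, 0 → 25 °C
Reagents that add atoms: (trimethylsilyl)diazomethane (C[Si](C)(C)C=[N+]=[N-])
Why: diazoalkane esterification of both acids, which needs no base and therefore cannot isomerise the β-allenic ester.

Step 12
Reactants: 19 dimethyl 2-(2-methoxy-2-oxoethyl)-1-methyl-3-(propa-1,2-dien-1-yl)cyclohexane-1,3-dicarboxylate; 20 (R)-4-[(tert-butyldimethylsilyl)oxy]cyclopent-2-en-1-one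
Product: 22 ring A allene triester bearing a 4-oxocyclopent-2-en-1-yl group on C6 (C8 defined; C6 epimers), via silyloxy ketone adduct 21 (not isolated)
Conditions: LiN(iPr)2, THF–DMPU, −78 °C; 20, −78 → −30 °C; DBU, −30 → 0 °C (short); aqueous NH4Cl
Reagents that add atoms: none
Why: conjugate addition–β-elimination, the standard entry from 4-oxygenated cyclopentenones to 4-substituted cyclopent-2-enones, in which the C6 lithium enolate (the only one that can form) adds anti to the silyloxy group and DBU then expels silanolate, so C8 forms in one configuration that is removed in step 14 and C6 as an epimer pair that is equilibrated in step 16.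

Step 13
Reactants: 22 ring A allene triester bearing a 4-oxocyclopent-2-en-1-yl group on C6
Product: 23 ring A allene triester bearing a 3-(hydroxymethyl)-4-oxocyclopent-2-en-1-yl group on C6 (C17 alcohol)
Conditions: 37% aqueous HCHO, imidazole, THF–H2O, 25 °C
Reagents that add atoms: formaldehyde (C=O)
Why: Morita–Baylis–Hillman hydroxymethylation of a cyclopentenone under imidazole catalysis, which places C17 on the enone α-carbon C16 without any reagent that attacks the allene.

Step 14
Reactants: 23 ring A allene triester bearing a 3-(hydroxymethyl)-4-oxocyclopent-2-en-1-yl group on C6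
Product: 24 ring A allene triester bearing a 4-[(tert-butyldimethylsilyl)oxy]-3-[[(tert-butyldimethylsilyl)oxy]methyl]cyclopenta-1,3-dien-1-yl group on C6 (cycloaddition precursor)
Conditions: tBuMe2SiOTf (2.4 equiv), Et3N, CH2Cl2, −78 → 23 °C
Reagents that add atoms: tert-butyldimethylsilyl triflate (CC(C)(C)[Si](C)(C)OS(=O)(=O)C(F)(F)F)
Why: silylation of the primary alcohol and silyl dienol ether formation under equilibrating silyl triflate–amine conditions, where loss of the γ-hydrogen H8 should give the linearly conjugated, fully substituted cyclopentadiene with C14 as the only sp3 ring carbon and C8 no longer stereogenic.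

Step 15
Reactants: 24 ring A allene triester bearing a 4-[(tert-butyldimethylsilyl)oxy]-3-[[(tert-butyldimethylsilyl)oxy]methyl]cyclopenta-1,3-dien-1-yl group on C6
Product: 25 trimethyl 13-[(tert-butyldimethylsilyl)oxy]-17-[(tert-butyldimethylsilyl)oxy]gibberella-11,15-diene-7,19,20-trioate (tetracycle; C6 epimers)
Conditions: IPrAuCl (chloro[1,3-bis(2,6-diisopropylphenyl)imidazol-2-ylidene]gold, 5 mol %), AgSbF6 (5 mol %), CH2Cl2, 4 Å molecular sieves, −20 → 0 °C
Reagents that add atoms: none
Why: Proposed new method: cationic monovalent gold binds the terminal allene and slips to C11, giving a gold-bound allyl cation over C9–C11–C12 that adds across the diene termini C8 and C13 in an asynchronous (4+3) cycloaddition (C8–C9 first, then C12 captures the silyloxy-stabilised cation at C13), and the resulting C11 gold carbene collapses by 1,2-hydride shift from C12 to the C11=C12 alkene. The closest known reaction type is the PtCl2- or gold-catalysed intramolecular (4+3) cycloaddition of allenedienes, established for acyclic dienes and terminally disubstituted allenes; here the diene is a cyclopentadiene and the distal allene carbon is unsubstituted, which the electron-rich 1-silyloxy diene is meant to offset. Ring B (C5, C6, C8, C9, C10) closes by 5-exo attack of C8 on the proximal allene carbon C9 through the three-atom tether C10–C5–C6, and ring C (C8, C9, C11, C12, C13, C14) closes when C12 bonds to C13, with C14 becoming the one-carbon bridge and the former cyclopentadiene becoming ring D. C8 and C13 are set together by the diene face that is attacked and C9 by the placement of C11: the tether ends are trans-diequatorial on the ring A chair, and an extended arrangement with the gold-bearing C11 over the small C14 methylene (not over the C15=C16 edge with its silyloxymethyl group), on the α-face that already carries the axial C19 and C20 esters, gives the natural sense with H9 cis to H5, which is expected but not assured. The step needs (4+3) over (4+2) or (3+2) periselectivity and hydride shift from C12 and not from C9; the σ-donor carbene ligand favours hydride over alkyl shift, the silyloxy group localises the intermediate charge on C13, and H9 lies equatorial on ring C, poorly aligned with the carbene p orbital. The low temperature is chosen so that the cycloaddition outruns 1,5-hydrogen shifts of the cyclopentadiene.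

Step 16
Reactants: 25 trimethyl 13-[(tert-butyldimethylsilyl)oxy]-17-[(tert-butyldimethylsilyl)oxy]gibberella-11,15-diene-7,19,20-trioate (C6 epimers)
Product: 26 the same tetracycle as the single 6β-ester (natural C6)
Conditions: NaOMe, MeOH, 50 °C
Reagents that add atoms: none
Why: base-mediated epimerisation through the C6 ester enolate, the only enolisable position, should settle on the 6β-ester that is trans to C4 on ring B, the thermodynamically preferred and natural configuration.

Step 17
Reactants: 26 trimethyl 13-[(tert-butyldimethylsilyl)oxy]-17-[(tert-butyldimethylsilyl)oxy]gibberella-11,15-diene-7,19,20-trioate (6β)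
Product: 27 trimethyl 13-[(tert-butyldimethylsilyl)oxy]-17-[(tert-butyldimethylsilyl)oxy]gibberell-15-ene-7,19,20-trioate
Conditions: H2 (3 atm), RhCl(PPh3)3 (10 mol %), benzene–EtOH, 25 °C
Reagents that add atoms: none
Why: homogeneous rhodium-catalysed hydrogenation, which reduces the cis-disubstituted C11=C12 bond but not the trisubstituted C15=C16 bond flanked by two quaternary carbons (diimide is avoided because it favours strained bridged alkenes), and which forms no stereocentre.

Step 18
Reactants: 27 trimethyl 13-[(tert-butyldimethylsilyl)oxy]-17-[(tert-butyldimethylsilyl)oxy]gibberell-15-ene-7,19,20-trioate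
Product: 28 trimethyl 13,17-dihydroxygibberell-15-ene-7,19,20-trioate
Conditions: Bu4NF, THF, 0 → 50 °C; aqueous NH4Cl
Reagents that add atoms: none
Why: fluoride desilylation removes the primary allylic silyl ether quickly and the tertiary bridgehead silyl ether on warming.

Step 19
Reactants: 28 trimethyl 13,17-dihydroxygibberell-15-ene-7,19,20-trioate
Product: 31 trimethyl 13-hydroxygibberell-16-ene-7,19,20-trioate (trimethyl ester of the target), via sulfonyl hydrazine 29 (not isolated), via allylic diazene 30 (not isolated)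
Conditions: 2-nitrobenzenesulfonylhydrazide, PPh3, diethyl azodicarboxylate, THF, −30 °C; then 23 °C
Reagents that add atoms: none
Why: reductive 1,3-transposition of an allylic alcohol by Mitsunobu displacement of the primary C17 hydroxyl with the sulfonyl hydrazide, loss of sulfinic acid and retro-ene loss of dinitrogen from the monoalkyl diazene, which delivers hydrogen to C15 and moves the double bond to C16=C17 while the tertiary 13-hydroxyl does not take part.

Step 20
Reactants: 31 trimethyl 13-hydroxygibberell-16-ene-7,19,20-trioate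
Product: 32 13-hydroxygibberell-16-ene-7,19,20-trioic acid (the target gibberellin)
Conditions: n-PrSLi, HMPA, 25 → 50 °C; then aqueous HCl
Reagents that add atoms: none
Why: SN2 demethylation of the three hindered methyl esters by thiolate in a dipolar aprotic solvent, the usual answer to neopentyl-type esters that resist saponification, which touches neither the stereocentres nor the 16-methylene.

**Compound list**

1 | 3-[(tert-butyldimethylsilyl)oxy]propanal | O=CCCO[Si](C)(C)C(C)(C)C | starting material
2 | (triphenylphosphoranylidene)acetaldehyde | O=CC=P(c1ccccc1)(c1ccccc1)c1ccccc1 | starting material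
3 | (E)-5-[(tert-butyldimethylsilyl)oxy]pent-2-enal | O=C/C=C/CCO[Si](C)(C)C(C)(C)C | intermediate
4 | dibenzyl malonate | O=C(CC(=O)OCc1ccccc1)OCc1ccccc1 | starting material
5 | dibenzyl 2-[(3R)-1-[(tert-butyldimethylsilyl)oxy]-5-oxopentan-3-yl]malonate | O=CC[C@H](C(C(=O)OCc1ccccc1)C(=O)OCc1ccccc1)CCO[Si](C)(C)C(C)(C)C | intermediate
6 | dibenzyl 2-[(3R)-1-[(tert-butyldimethylsilyl)oxy]-5-methoxy-5-oxopentan-3-yl]malonate | COC(=O)C[C@H](C(C(=O)OCc1ccccc1)C(=O)OCc1ccccc1)CCO[Si](C)(C)C(C)(C)C | intermediate
7 | 1,3-dibromopropane | BrCCCBr | starting material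
8 | dibenzyl 2-(3-bromopropyl)-2-[(3R)-1-[(tert-butyldimethylsilyl)oxy]-5-methoxy-5-oxopentan-3-yl]malonate | COC(=O)C[C@H](C(CCCBr)(C(=O)OCc1ccccc1)C(=O)OCc1ccccc1)CCO[Si](C)(C)C(C)(C)C | intermediate
9 | 1,1-dibenzyl 3-methyl (2R)-2-[2-[(tert-butyldimethylsilyl)oxy]ethyl]cyclohexane-1,1,3-tricarboxylate (C4 epimers) | COC(=O)C1CCCC(C(=O)OCc2ccccc2)(C(=O)OCc2ccccc2)[C@@H]1CCO[Si](C)(C)C(C)(C)C | intermediate
10 | 1,1-dibenzyl 3-methyl (2R,3R)-2-[2-[(tert-butyldimethylsilyl)oxy]ethyl]-3-methylcyclohexane-1,1,3-tricarboxylate | O=C(OCc2ccccc2)C1(C(=O)OCc2ccccc2)CCC[C@@](C)(C(=O)OC)[C@H]1CCO[Si](C)(C)C(C)(C)C | intermediate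
11 | 2-[2-[(tert-butyldimethylsilyl)oxy]ethyl]-3-(methoxycarbonyl)-3-methylcyclohexane-1,1-dicarboxylic acid (not isolated) | O=C(O)C1(C(=O)O)CCC[C@@](C)(C(=O)OC)[C@H]1CCO[Si](C)(C)C(C)(C)C | intermediate
12 | 2-[2-[(tert-butyldimethylsilyl)oxy]ethyl]-3-(methoxycarbonyl)-3-methylcyclohexane-1-carboxylic acid (C10 epimers) | O=C(O)C1CCC[C@@](C)(C(=O)OC)[C@H]1CCO[Si](C)(C)C(C)(C)C | intermediate
13 | propargyl bromide | C#CCBr | starting material
14 | 1-methyl 3-(prop-2-yn-1-yl) 2-[2-[(tert-butyldimethylsilyl)oxy]ethyl]-1-methylcyclohexane-1,3-dicarboxylate (C10 epimers) | C#CCOC(=O)C1CCC[C@@](C)(C(=O)OC)[C@H]1CCO[Si](C)(C)C(C)(C)C | intermediate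
15 | trimethylsilyl ketene acetal of 14 at C10 (not isolated) | C#CCOC(O[Si](C)(C)C)=C1CCC[C@@](C)(C(=O)OC)[C@H]1CCO[Si](C)(C)C(C)(C)C | intermediate
16 | trimethylsilyl ester of 17 (not isolated) | C=C=C[C@]1(C(=O)O[Si](C)(C)C)CCC[C@@](C)(C(=O)OC)[C@H]1CCO[Si](C)(C)C(C)(C)C | intermediate
17 | 2-[2-[(tert-butyldimethylsilyl)oxy]ethyl]-3-(methoxycarbonyl)-3-methyl-1-(propa-1,2-dien-1-yl)cyclohexane-1-carboxylic acid | C=C=C[C@]1(C(=O)O)CCC[C@@](C)(C(=O)OC)[C@H]1CCO[Si](C)(C)C(C)(C)C | intermediate
18 | 2-(carboxymethyl)-3-(methoxycarbonyl)-3-methyl-1-(propa-1,2-dien-1-yl)cyclohexane-1-carboxylic acid | C=C=C[C@]1(C(=O)O)CCC[C@@](C)(C(=O)OC)[C@H]1CC(=O)O | intermediate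
19 | dimethyl 2-(2-methoxy-2-oxoethyl)-1-methyl-3-(propa-1,2-dien-1-yl)cyclohexane-1,3-dicarboxylate (ring A allene triester) | C=C=C[C@]1(C(=O)OC)CCC[C@@](C)(C(=O)OC)[C@H]1CC(=O)OC | intermediate
20 | (R)-4-[(tert-butyldimethylsilyl)oxy]cyclopent-2-en-1-one | O=C1C=C[C@H](O[Si](C)(C)C(C)(C)C)C1 | starting material
21 | conjugate adduct: 19 carrying a trans-2-[(tert-butyldimethylsilyl)oxy]-4-oxocyclopentyl group on C6 (C6 epimers; not isolated) | C=C=C[C@]1(C(=O)OC)CCC[C@@](C)(C(=O)OC)[C@H]1C(C(=O)OC)[C@@H]2CC(=O)C[C@H]2O[Si](C)(C)C(C)(C)C | intermediate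
22 | 19 carrying a 4-oxocyclopent-2-en-1-yl group on C6 (C6 epimers) | C=C=C[C@]1(C(=O)OC)CCC[C@@](C)(C(=O)OC)[C@H]1C(C(=O)OC)[C@H]2C=CC(=O)C2 | intermediate
23 | 19 carrying a 3-(hydroxymethyl)-4-oxocyclopent-2-en-1-yl group on C6 (C6 epimers) | C=C=C[C@]1(C(=O)OC)CCC[C@@](C)(C(=O)OC)[C@H]1C(C(=O)OC)[C@H]2C=C(CO)C(=O)C2 | intermediate
24 | cycloaddition precursor: 19 carrying a 4-[(tert-butyldimethylsilyl)oxy]-3-[[(tert-butyldimethylsilyl)oxy]methyl]cyclopenta-1,3-dien-1-yl group on C6 (C6 epimers) | C=C=C[C@]1(C(=O)OC)CCC[C@@](C)(C(=O)OC)[C@H]1C(C(=O)OC)C2=CC(CO[Si](C)(C)C(C)(C)C)=C(O[Si](C)(C)C(C)(C)C)C2 | intermediate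
25 | trimethyl 13,17-bis[(tert-butyldimethylsilyl)oxy]gibberella-11,15-diene-7,19,20-trioate (C6 epimers) | CC(C)(C)[Si](C)(C)OCC1=C[C@]23C[C@@]1(O[Si](C)(C)C(C)(C)C)C=C[C@H]2[C@]1(C(=O)OC)CCC[C@@](C)(C(=O)OC)[C@H]1C3C(=O)OC | intermediate
26 | trimethyl 13,17-bis[(tert-butyldimethylsilyl)oxy]gibberella-11,15-diene-7,19,20-trioate (6β-ester) | CC(C)(C)[Si](C)(C)OCC1=C[C@]23C[C@@]1(O[Si](C)(C)C(C)(C)C)C=C[C@H]2[C@]1(C(=O)OC)CCC[C@@](C)(C(=O)OC)[C@H]1[C@@H]3C(=O)OC | intermediate
27 | trimethyl 13,17-bis[(tert-butyldimethylsilyl)oxy]gibberell-15-ene-7,19,20-trioate | CC(C)(C)[Si](C)(C)OCC1=C[C@]23C[C@@]1(O[Si](C)(C)C(C)(C)C)CC[C@H]2[C@]1(C(=O)OC)CCC[C@@](C)(C(=O)OC)[C@H]1[C@@H]3C(=O)OC | intermediate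
28 | trimethyl 13,17-dihydroxygibberell-15-ene-7,19,20-trioate | OCC1=C[C@]23C[C@@]1(O)CC[C@H]2[C@]1(C(=O)OC)CCC[C@@](C)(C(=O)OC)[C@H]1[C@@H]3C(=O)OC | intermediate
29 | N-(C17-allyl)-N-(2-nitrobenzenesulfonyl)hydrazine of 28 (not isolated) | NN(CC1=C[C@]23C[C@@]1(O)CC[C@H]2[C@]1(C(=O)OC)CCC[C@@](C)(C(=O)OC)[C@H]1[C@@H]3C(=O)OC)S(=O)(=O)c1ccccc1[N+](=O)[O-] | intermediate
30 | C17 allylic diazene (not isolated) | N=NCC1=C[C@]23C[C@@]1(O)CC[C@H]2[C@]1(C(=O)OC)CCC[C@@](C)(C(=O)OC)[C@H]1[C@@H]3C(=O)OC | intermediate
31 | trimethyl 13-hydroxygibberell-16-ene-7,19,20-trioate (trimethyl ester of the target) | C=C1C[C@]23C[C@@]1(O)CC[C@H]2[C@]1(C(=O)OC)CCC[C@@](C)(C(=O)OC)[C@H]1[C@@H]3C(=O)OC | intermediate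
32 | 13-hydroxygibberell-16-ene-7,19,20-trioic acid (the target gibberellin) | C=C1C[C@]23C[C@@]1(O)CC[C@H]2[C@]1(C(=O)O)CCC[C@@](C)(C(=O)O)[C@H]1[C@@H]3C(=O)O | target

**Step count**

Total steps: 20. Longest linear sequence: 20 steps (1 → 32); 2, 4, 7, 13 and 20 enter as purchased reagents.

**Steps most likely to fail**

1. Step 15 (Proposed new method). What may go wrong: attack on the wrong diene face, or the compact arrangement in place of the extended one, giving the wrong sense at C8, C9 and C13; arrest after the first C–C bond or ring contraction to a (4+2) or (3+2) adduct; hydride shift from C9; 1,5-hydrogen shift of the cyclopentadiene before it reacts; reversible capture of the activated allene by the C20 ester carbonyl. Fallback with known reactions, closing the two bonds one after the other, setting out from 24 and coming back at 28: a gold-catalysed Conia-ene-type carbocyclisation of the silyl dienol ether onto the allene in the presence of methanol (Ph3PAuCl, AgOTf, CH2Cl2–MeOH, 0 °C) would form only C8–C9 and, after protodeauration and loss of the enol silyl group, give the ring B vinyl enone F1. Hydroboration of the vinyl group with 9-BBN and oxidation with NaBO3 would give the C12 alcohol F2, and iodine, PPh3 and imidazole the primary iodide F3. SmI2 in THF–HMPA would then close ring C by intramolecular Barbier addition of C12 to the C13 ketone, giving the bridgehead alcohol F4. NaOMe in MeOH would equilibrate C6 to the 6β-ester F5, and Bu4NF would remove the remaining silyl ether to reach diol 28.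

2. Step 12. What may go wrong: 1,2-addition or simple proton transfer in place of conjugate addition by the very hindered C6 enolate, and base-induced migration of the enone double bond into conjugation with C8 during the elimination. Fallback, setting out from 19 and coming back at 22: the ester would be converted with LiN(iPr)2 and Me3SiCl into the ketene silyl acetal F6, which as a neutral nucleophile would add to 20 in a Mukaiyama–Michael reaction under catalytic Me3SiOTf in CH2Cl2 at −78 °C; mild desilylating work-up would give adduct 21, and brief DBU treatment would give 22.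

3. Step 9. What may go wrong: incomplete soft enolisation of the hindered tertiary C10–H, or silylation at the alkyne terminus, so that no rearrangement takes place. Fallback, setting out from 12 and coming back at 17, moving the sigmatropic step to the aldehyde oxidation level where no enolate base is needed: BH3·SMe2 would reduce the acid selectively to the primary alcohol F7 and Dess–Martin periodinane would give the aldehyde F8. Heating F8 with propargyl alcohol and catalytic pyridinium tosylate in toluene with removal of water would form the propargyl enol ether, which rearranges (Saucy–Marbet-type Claisen) to the α-allenyl aldehyde F9, again anti to the C5 side chain. NaClO2, NaH2PO4 and 2-methyl-2-butene would oxidise F9 to acid 17.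

Further compounds
F1 | step 15 | ring B vinyl enone: C8 spiro-linked 3-[[(tert-butyldimethylsilyl)oxy]methyl]-4-oxocyclopent-2-ene, 9-vinyl (C6 epimers) | CC(C)(C)[Si](C)(C)OCC1=C[C@]2(CC1=O)[C@@H](C=C)[C@]1(C(=O)OC)CCC[C@@](C)(C(=O)OC)[C@H]1C2C(=O)OC
F2 | step 15 | C12 primary alcohol from F1 | CC(C)(C)[Si](C)(C)OCC1=C[C@]2(CC1=O)[C@@H](CCO)[C@]1(C(=O)OC)CCC[C@@](C)(C(=O)OC)[C@H]1C2C(=O)OC
F3 | step 15 | C12 primary iodide from F2 | CC(C)(C)[Si](C)(C)OCC1=C[C@]2(CC1=O)[C@@H](CCI)[C@]1(C(=O)OC)CCC[C@@](C)(C(=O)OC)[C@H]1C2C(=O)OC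
F4 | step 15 | trimethyl 17-[(tert-butyldimethylsilyl)oxy]-13-hydroxygibberell-15-ene-7,19,20-trioate (C6 epimers) | CC(C)(C)[Si](C)(C)OCC1=C[C@]23C[C@@]1(O)CC[C@H]2[C@]1(C(=O)OC)CCC[C@@](C)(C(=O)OC)[C@H]1C3C(=O)OC
F5 | step 15 | trimethyl 17-[(tert-butyldimethylsilyl)oxy]-13-hydroxygibberell-15-ene-7,19,20-trioate (6β-ester) | CC(C)(C)[Si](C)(C)OCC1=C[C@]23C[C@@]1(O)CC[C@H]2[C@]1(C(=O)OC)CCC[C@@](C)(C(=O)OC)[C@H]1[C@@H]3C(=O)OC
F6 | step 12 | ketene methyl trimethylsilyl acetal of 19 at C6 | C=C=C[C@]1(C(=O)OC)CCC[C@@](C)(C(=O)OC)[C@H]1C=C(OC)O[Si](C)(C)C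
F7 | step 9 | methyl 2-[2-[(tert-butyldimethylsilyl)oxy]ethyl]-3-(hydroxymethyl)-1-methylcyclohexane-1-carboxylate (C10 epimers) | OCC1CCC[C@@](C)(C(=O)OC)[C@H]1CCO[Si](C)(C)C(C)(C)C
F8 | step 9 | methyl 2-[2-[(tert-butyldimethylsilyl)oxy]ethyl]-3-formyl-1-methylcyclohexane-1-carboxylate (C10 epimers) | O=CC1CCC[C@@](C)(C(=O)OC)[C@H]1CCO[Si](C)(C)C(C)(C)C
F9 | step 9 | methyl 2-[2-[(tert-butyldimethylsilyl)oxy]ethyl]-3-formyl-1-methyl-3-(propa-1,2-dien-1-yl)cyclohexane-1-carboxylate | C=C=C[C@]1(C=O)CCC[C@@](C)(C(=O)OC)[C@H]1CCO[Si](C)(C)C(C)(C)C
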